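**Assumption:** the target has no stereocentre or other stereo-element (it is achiral), so there is nothing to set and "single enantiomer" is met trivially.

## Retrosynthetic overview

1. Both benzene rings are bought ready-made in one commodity ester, methyl 2,4-dihydroxy-3,6-dimethylbenzoate 1; no ring is formed in the route.
2. 1 ⇒ (2, 3, one pot) ⇒ common phenol 4, which already carries the 2-OMe/4-OH pattern of both halves.
3. Ring A: 4 ⇒ aldehyde 5 ⇒ phenol 6 (the extra ring methyl by formylation/reduction).
4. Ring B: 4 ⇒ chloride 7 ⇒ (acylium 8) ⇒ hydroxy acid 9.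
5. Key disconnection, made last: the depside C(acyl)–O(aryl) bond, 9 + 6 ⇒ (10, 11) ⇒ target 12, with both partners unprotected.

## Route

**Step 1**
Reactants: 1 methyl 2,4-dihydroxy-3,6-dimethylbenzoate
Product: 4 methyl 4-hydroxy-2-methoxy-3,6-dimethylbenzoate, via mono-MOM ether 2 (not isolated), via methylated MOM ether 3 (not isolated)
Conditions: MOMCl (1.05 equiv), K2CO3 (3 equiv), acetone, 0 °C to rt; then MeI (3 equiv), reflux, 24 h; then MeOH, conc. HCl (pH < 1), 50 °C
Reagents that add atoms: iodomethane, CI; chloromethyl methyl ether, COCCl (its atoms stay only in 2 and 3)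
Why: Williamson O-alkylation in which the free, more acidic 4-OH takes the single equivalent of MOMCl while the ester-chelated 2-OH reacts only with excess MeI at reflux, after which acid-catalysed acetal exchange with MeOH removes the MOM group and leaves the hindered methyl ester and the aryl methyl ether untouched.

**Step 2**
Reactants: 4 methyl 4-hydroxy-2-methoxy-3,6-dimethylbenzoate
Product: 5 methyl 3-formyl-4-hydroxy-6-methoxy-2,5-dimethylbenzoate
Conditions: MgCl2 (2 equiv), Et3N (4 equiv), paraformaldehyde (6 equiv), MeCN, reflux; 1 M HCl work-up
Reagents that add atoms: formaldehyde (as paraformaldehyde), C=O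
Why: Casnati–Skattebøl ortho-formylation, in which the magnesium phenoxide delivers formaldehyde to the ortho carbon (the only unsubstituted ring position) and a second formaldehyde oxidises the salicyl alkoxide to the aldehyde by hydride transfer.

**Step 3**
Reactants: 5 methyl 3-formyl-4-hydroxy-6-methoxy-2,5-dimethylbenzoate
Product: 6 methyl 4-hydroxy-2-methoxy-3,5,6-trimethylbenzoate
Conditions: Et3SiH (4 equiv), TFA, 0 °C to rt
Reagents that add atoms: none
Why: Ionic hydrogenation, in which the protonated aldehyde and then the ortho-hydroxy-stabilised benzylic cation each take hydride from the silane, with no free ring position left for Friedel–Crafts side reactions.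

**Step 4**
Reactants: 4 methyl 4-hydroxy-2-methoxy-3,6-dimethylbenzoate
Product: 7 methyl 3-chloro-4-hydroxy-6-methoxy-2,5-dimethylbenzoate
Conditions: SO2Cl2 (1.05 equiv), CH2Cl2, 0 °C to rt, dark
Reagents that add atoms: sulfuryl chloride, ClS(Cl)(=O)=O
Why: Electrophilic aromatic chlorination at the only open ring position, ortho to the free phenol, under ionic conditions that leave the benzylic methyl groups alone.

**Step 5**
Reactants: 7 methyl 3-chloro-4-hydroxy-6-methoxy-2,5-dimethylbenzoate
Product: 9 3-chloro-4-hydroxy-6-methoxy-2,5-dimethylbenzoic acid, via acylium ion 8 (not isolated)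
Conditions: conc. H2SO4, 0 °C to rt, 1 h; then poured onto ice
Reagents that add atoms: water, O
Why: A_AC1 ester cleavage (the sulfuric-acid method for 2,6-disubstituted benzoates), in which the twisted, donor-substituted ester ionises to acylium ion 8 that water captures on quenching, while the fully substituted ring cannot be sulfonated.

**Step 6**
Reactants: 9 3-chloro-4-hydroxy-6-methoxy-2,5-dimethylbenzoic acid (1.0 equiv); 6 methyl 4-hydroxy-2-methoxy-3,5,6-trimethylbenzoate (1.3 equiv)
Product: 12 methyl 4-[(3-chloro-4-hydroxy-6-methoxy-2,5-dimethylbenzoyl)oxy]-2-methoxy-3,5,6-trimethylbenzoate, via O-acylisourea 10 (not isolated), via oxoketene 11 (not isolated)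
Conditions: DIC (1.1 equiv), MeCN, 0 °C to rt, 1 h; then DBU (1.2 equiv), 40 °C, 12 h; AcOH quench
Reagents that add atoms: N,N'-diisopropylcarbodiimide, CC(C)N=C=NC(C)C (its atoms stay only in 10)
Why: Proposed new method: a protecting-group-free, self-correcting depside coupling by dissociative (E1cB) aroyl transfer, in which the carbodiimide turns the hindered acid into O-acylisourea 10 (phenols do not add to DIC) and, once DBU deprotonates the acidic 4-OH (estimated pKa about 7, ortho-Cl), the phenoxide expels diisopropylurea to give p-oxoketene 11 (the perpendicular twist of the 2,6-disubstituted acyl group aligns the ring π-system with the breaking C–O bond), whose sp carbon avoids the crowded tetrahedral intermediate and is captured by the hindered phenol 6; any self-ester, anhydride or trimer formed from the phenoxide of 9 or 12 is an acyl derivative of the more acidic ring-B phenol and re-ionises to 11 roughly a thousand times faster than 12 (estimated from the steep leaving-group dependence of E1cB acyl transfer), so the mixture funnels to 12, the ester of the less acidic phenol (estimated pKa about 9); the closest known reaction types are the E1cB hydrolysis of aryl 4-hydroxybenzoates through p-oxoketenes (known as a mechanism, not as a preparative coupling), Steglich carbodiimide esterification and TFAA-mediated depside coupling through acylium ions.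

## Compound list

1 | methyl 2,4-dihydroxy-3,6-dimethylbenzoate (Evernyl) | COC(=O)c1c(C)cc(O)c(C)c1O | starting material
2 | methyl 2-hydroxy-4-(methoxymethoxy)-3,6-dimethylbenzoate | COC(=O)c1c(C)cc(OCOC)c(C)c1O | intermediate (not isolated)
3 | methyl 2-methoxy-4-(methoxymethoxy)-3,6-dimethylbenzoate | COC(=O)c1c(C)cc(OCOC)c(C)c1OC | intermediate (not isolated)
4 | methyl 4-hydroxy-2-methoxy-3,6-dimethylbenzoate | COC(=O)c1c(C)cc(O)c(C)c1OC | intermediate
5 | methyl 3-formyl-4-hydroxy-6-methoxy-2,5-dimethylbenzoate | COC(=O)c1c(C)c(C=O)c(O)c(C)c1OC | intermediate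
6 | methyl 4-hydroxy-2-methoxy-3,5,6-trimethylbenzoate | COC(=O)c1c(C)c(C)c(O)c(C)c1OC | intermediate
7 | methyl 3-chloro-4-hydroxy-6-methoxy-2,5-dimethylbenzoate | COC(=O)c1c(C)c(Cl)c(O)c(C)c1OC | intermediate
8 | 3-chloro-4-hydroxy-6-methoxy-2,5-dimethylbenzoyl cation (acylium ion, in H2SO4) | [O+]#Cc1c(C)c(Cl)c(O)c(C)c1OC | intermediate (not isolated)
9 | 3-chloro-4-hydroxy-6-methoxy-2,5-dimethylbenzoic acid | OC(=O)c1c(C)c(Cl)c(O)c(C)c1OC | intermediate
10 | O-(3-chloro-4-hydroxy-6-methoxy-2,5-dimethylbenzoyl)-N,N'-diisopropylisourea | CC(C)N=C(NC(C)C)OC(=O)c1c(C)c(Cl)c(O)c(C)c1OC | intermediate (not isolated)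
11 | 2-chloro-5-methoxy-3,6-dimethyl-4-(oxomethylidene)cyclohexa-2,5-dien-1-one (p-oxoketene) | O=C=C1C(C)=C(Cl)C(=O)C(C)=C1OC | intermediate (not isolated)
12 | methyl 4-[(3-chloro-4-hydroxy-6-methoxy-2,5-dimethylbenzoyl)oxy]-2-methoxy-3,5,6-trimethylbenzoate | COC(=O)c1c(C)c(C)c(OC(=O)c2c(C)c(Cl)c(O)c(C)c2OC)c(C)c1OC | target

## Step count and risks

Total step count: 6. Longest linear sequence: 4 steps (1 → 4 → 5 → 6 → 12, or 1 → 4 → 7 → 9 → 12).

The three steps most likely to fail:

**Step 6 (the proposed new coupling).** Risks are irreversible N-acylurea formation, incomplete unzipping of ring-B self-esters, or slow capture of 11 by the di-ortho-methyl phenol. The fallback is the known protected depside route and sets out from 9. Acetylation (Ac2O, pyridine, cat. DMAP, rt, aqueous work-up to hydrolyse the mixed anhydride) gives 4-acetoxy-3-chloro-6-methoxy-2,5-dimethylbenzoic acid F2. Classical depside coupling of this acid with 6 (TFAA, toluene, rt, mixed anhydride/acylium acylation) gives methyl 4-[(4-acetoxy-3-chloro-6-methoxy-2,5-dimethylbenzoyl)oxy]-2-methoxy-3,5,6-trimethylbenzoate F3. Acid methanolysis of the unhindered aryl acetate (1.25 M HCl in MeOH, rt), which the tetra-ortho-substituted depside ester survives, comes back to the route at 12.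

**Step 5 (cleavage of the 2,6-disubstituted methyl ester).** Risks are protodecarboxylation of the electron-rich acid on quenching or partial loss of the aryl methyl ether in sulfuric acid. The fallback sets out from 7 and attacks the other bond of the ester from the basic side. Lithium propanethiolate (3 equiv, from n-PrSH and n-BuLi) in DMPU–THF at rt to 50 °C cleaves the O–CH3 bond by SN2 attack at the ester methyl. This is far faster than attack at the aryl methyl ether, and acidification delivers the acid directly, so the fallback comes back to the route at 9 and makes no compound outside the list (none F0).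

**Step 2 (formylation at the last, flanked ring position).** Risks are sluggish reaction next to the methyl group and methoxymethyl by-products on long heating. The fallback installs the methyl group by halogenation and cross-coupling instead; it sets out from 4 and bypasses 5. Bromination (NBS, MeCN, 0 °C) at the same and only free position gives methyl 3-bromo-4-hydroxy-6-methoxy-2,5-dimethylbenzoate F1. Suzuki–Miyaura methylation (trimethylboroxine, Pd(OAc)2/SPhos, K3PO4, dioxane–water, 100 °C) comes back to the route at 6.

## Further compounds

F1 | step 2 | methyl 3-bromo-4-hydroxy-6-methoxy-2,5-dimethylbenzoate | COC(=O)c1c(C)c(Br)c(O)c(C)c1OC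
F0 | step 5 | none | none
F2 | step 6 | 4-acetoxy-3-chloro-6-methoxy-2,5-dimethylbenzoic acid | OC(=O)c1c(C)c(Cl)c(OC(C)=O)c(C)c1OC
F3 | step 6 | methyl 4-[(4-acetoxy-3-chloro-6-methoxy-2,5-dimethylbenzoyl)oxy]-2-methoxy-3,5,6-trimethylbenzoate | COC(=O)c1c(C)c(C)c(OC(=O)c2c(C)c(Cl)c(OC(C)=O)c(C)c2OC)c(C)c1OC
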